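The earlier runs and the new flask are calculated for an exercise; the scatter is artificial.

As the chemist on this series, I had to decide whether the flask could keep the initiator charge of the earlier runs, 0.28 mM, or needed more.

| setting | beta | eta | theta | flask |
|---|---|---|---|---|
| substrate | 6 mM | 9 mM | 12 mM | 12 mM |
| reagent | 10.8 mM | 10.8 mM | 5.4 mM | 10.8 mM |
| scavenger | 12 mM | 12 mM | 12 mM | 12.0 mM |
| initiator | 0.28 mM | 0.28 mM | 0.28 mM | 0.28 mM |
| remark | run made earlier | run made earlier | run made earlier |  |
| time |  |  |  | 6.0 h |

| run | time / h | substrate / % | product / % |
|---|---|---|---|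
| beta | 0.833 | 0.6 | 96.2 |
| beta | 2.00 | 0 | 94.4 |
| beta | 4.00 | 0.5 | 96.2 |
| beta | 6.00 | 0 | 95.2 |
| eta | 1.50 | 0 | 94.3 |
| eta | 3.00 | 0 | 95.2 |
| eta | 5.00 | 0 | 96.1 |
| eta | 6.00 | 0.7 | 94.8 |
| theta | 0.833 | 56.8 | 39.5 |
| theta | 2.00 | 56.1 | 39.8 |
| theta | 4.00 | 55.5 | 41.7 |
| theta | 6.00 | 54.9 | 42.3 |

(each reading ± 1 percentage point)

* part of the substrate that has reacted at 6.0 h
* share of the unused reagent that is free and not bound as idle adduct, at 6.0 h

- the analysis behind the earlier runs scatters by 1 percentage point, standard deviation
- the earlier runs do not show how much of reagent is bound; that part of a forecast is a guess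

Theta stood at 45.1% reacted at 6.00 h, close to the 45.0% its reagent pays for one to one. Reagent looked like the limiting reagent in theta, and the flask's reagent pays one to one for 90.0% of its substrate, which I took as my upper mark. Whether the flask would reach that mark I judged from the initiator, so I reckoned c(reagent)/c(initiator), which for the flask is 38.6. I call this the turns demanded: the substrate turns each charged initiator must carry for the reagent to be used up.

Eta, with 0% substrate at 1.50 h, had shown 32.1 turns per initiator, and beta and theta had shown fewer. The flask demanded more than eta had shown, so the upper mark was unproven. Eta's turns, on the flask's charges, pay for 75.0% of its substrate, which I took as my lower mark. I also planned on no help from standing, since theta's substrate fell by 1.9 percentage points between its first and last samples. I left the initiator unchanged, to test that gap, and expected c between the two marks. The runs do not show bound reagent, so I set no figure for the free share.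

The forecast said 89% reacted and 20% free, holding that “most of it is probably bound”. The flask gave 86.4% reacted and 100% free.

    reagent + first chain carrier → product + second chain carrier (k = 28000 L mol⁻¹ s⁻¹)
    reagent + released group ⇌ idle adduct, settled at all times (K = 20.0 L mol⁻¹)
    initiator → 2 initiating radical (k = 0.00510 s⁻¹)
    2 first chain carrier → ended chains A (k = 1.30 × 10⁷ L mol⁻¹ s⁻¹)
    2 second chain carrier → ended chains B (k = 5.60 × 10⁷ L mol⁻¹ s⁻¹)
    scavenger + released group → scavenged by-product (k = 32.0 L mol⁻¹ s⁻¹)
    first chain carrier → ended carrier (k = 2.60 s⁻¹)
    substrate + second chain carrier → released group + first chain carrier (k = 1.10 × 10⁶ L mol⁻¹ s⁻¹)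
    substrate + initiating radical → capped initiator + first chain carrier (k = 1.50 × 10⁶ L mol⁻¹ s⁻¹)

The flask delivered 37.0 turns per initiator, fewer than the 38.6 demanded, and at 6.00 h it held 9.2% of its reagent with initiator at 0%. A neighbouring flask, charged with 0.17 mM initiator, demanded 63.5 turns, more than the flask had delivered, so I reckoned that reagent would again be left over. That neighbouring flask reached 76.5% reacted, or 54.0 turns per initiator, which is fewer than it demanded, and it kept 18% of its reagent.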